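**Plan**

Numbering: ring O1–O2–C3(OH)–C4–C5–C6; side chain C1′–C10′ (C2′ carries the methyl group, C9′=C10′ is the styrene).

1. Retrosynthetic cuts, in order: C3–OH ⇒ C3–OMe; the C6–CH3 bond (methyl nucleophile + cyclic peroxycarbenium ion at C6); both C–O bonds of the peroxide (H2O2 + mono-ketal of a 1,4-diketone); C6–C1′ (Grignard + Weinreb amide); C3′–C4′ (Cu-catalysed sp3–sp3 coupling).
2. Forward: the chain is joined at C3′–C4′, then at C6–C1′. H2O2 then closes the 1,2-dioxane between the two carbonyl-level carbons C3 and C6 under thermodynamic control. The quaternary peroxide carbon C6 is made last, inside the ring, by C–C and not C–O bond formation.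
3. Stereochemistry: C4 from commercial (R)-2-methylsuccinic acid 4-methyl ester, whose chain maps onto C3–C4(CH3)–C5–C6; C2′ from commercial (S)-3-bromo-2-methylpropan-1-ol; the Z-alkene from a Lindlar reduction; C6 from axial methyl delivery to the ring cation under control of C4; C3 from anomeric equilibration.
4. Enabling feature: C3 and C6, the carbons bearing O2 and O1, stand 1,4, and C6 is formally a methylated ketone carbon. In the target chair the C6 methyl is axial and trans to the equatorial C4 methyl, which is the kinetic result of axial attack on a 1,2-dioxan-3-ylium half-chair. The anomeric mixtures at C6 and C3 of the precursors therefore converge on one isomer.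

Key step: step 12

Assumption: the (3S) hemiketal (axial OH, equatorial CH3, anomeric effect) is the thermodynamically preferred C3 configuration and is reached by ring–chain equilibration; C4 and C6 have no comparable bias (CH3 and CH2R at C6 are nearly equal in size) and must be set kinetically.

**Route**

Step 1
Reactants: 1 hept-6-yn-1-ol; 2 iodobenzene
Product: 3 7-phenylhept-6-yn-1-ol
Conditions: PdCl2(PPh3)2 (2 mol %), CuI (4 mol %), Et3N, THF, rt
Reagents that add atoms: none
Why: Sonogashira coupling of a terminal alkyne with an aryl iodide should proceed at room temperature and tolerates the free primary alcohol.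

Step 2
Reactants: 3 7-phenylhept-6-yn-1-ol
Product: 4 (Z)-7-phenylhept-6-en-1-ol
Conditions: H2 (1 atm), Lindlar catalyst, quinoline, EtOAc, rt, stopped after 1 equiv H2
Reagents that add atoms: none
Why: Lindlar semihydrogenation delivers H2 syn to the alkyne on the poisoned Pd surface and should give the (Z)-styrene, the only source of the C9′=C10′ geometry, which no later step touches.

Step 3
Reactants: 4 (Z)-7-phenylhept-6-en-1-ol
Product: 5 (Z)-(7-bromohept-1-en-1-yl)benzene
Conditions: CBr4, PPh3, CH2Cl2, 0 °C
Reagents that add atoms: carbon tetrabromide, BrC(Br)(Br)Br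
Why: Appel reaction, an SN2 displacement of the activated primary alkoxyphosphonium ion by bromide that leaves the Z-alkene untouched.

Step 4
Reactants: 5 (Z)-(7-bromohept-1-en-1-yl)benzene; 6 (S)-3-bromo-2-methylpropan-1-ol
Product: 9 (2R,9Z)-2-methyl-10-phenyldec-9-en-1-ol, via Grignard reagent 7 (not isolated), via magnesium alkoxide 8 (not isolated)
Conditions: 5, Mg, THF, 40 °C; 6, MeMgCl (1.0 equiv), THF, −20 °C; then combined, Li2CuCl4 (5 mol %), NMP, THF, 0 °C → rt; aq. NH4Cl
Reagents that add atoms: none
Why: Kochi-type copper-catalysed sp3–sp3 coupling of a primary Grignard reagent with a primary bromide whose hydroxyl is masked in the flask as its magnesium alkoxide; the C2′ stereocentre comes from the building block and is not involved, its descriptor changing from S to R only because CH2Br outranks CH2OH in 6 while CH2OH outranks the new alkyl chain in 9.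

Step 5
Reactants: 9 (2R,9Z)-2-methyl-10-phenyldec-9-en-1-ol
Product: 10 [(1Z,9R)-10-bromo-9-methyldec-1-en-1-yl]benzene
Conditions: CBr4, PPh3, CH2Cl2, 0 °C
Reagents that add atoms: carbon tetrabromide, BrC(Br)(Br)Br
Why: Appel reaction at the primary carbon; the neighbouring C2′ stereocentre carries no acidic hydrogen and is not touched.

Step 6
Reactants: 11 (R)-4-methoxy-2-methyl-4-oxobutanoic acid [(R)-2-methylsuccinic acid 4-methyl ester]
Product: 13 methyl (3R)-3-methyl-4-oxopentanoate, via acid chloride 12 (not isolated)
Conditions: (COCl)2, DMF (cat.), CH2Cl2, 0 °C → rt, evaporate; Me2CuLi (from MeLi, CuI), Et2O, −78 °C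
Reagents that add atoms: lithium dimethylcuprate, [Li+].C[Cu-]C
Why: Ketone synthesis from an acid chloride and a Gilman cuprate, which stops at the ketone and ignores the methyl ester at −78 °C; no amine base is present, so ketene formation and loss of the C4 configuration (α to the acyl group) should be avoided.

Step 7
Reactants: 13 methyl (3R)-3-methyl-4-oxopentanoate
Product: 14 methyl (3R)-4,4-dimethoxy-3-methylpentanoate
Conditions: HC(OMe)3, MeOH, p-TsOH·H2O (2 mol %), rt; Et3N quench
Reagents that add atoms: trimethyl orthoformate, COC(OC)OC; methanol, CO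
Why: Acid-catalysed ketalisation driven by the orthoformate as water scavenger, run with a trace of acid at room temperature so that enolisation towards C4 stays slow; the ketal masks C3 against the organomagnesium reagents of steps 8 and 9 and later supplies the C3 methoxy group.

Step 8
Reactants: 14 methyl (3R)-4,4-dimethoxy-3-methylpentanoate
Product: 15 (3R)-N,4,4-trimethoxy-N,3-dimethylpentanamide
Conditions: MeNH(OMe)·HCl, i-PrMgCl, THF, −20 °C
Reagents that add atoms: N,O-dimethylhydroxylamine hydrochloride, CNOC.Cl
Why: Aminolysis of the methyl ester by the magnesium amide of N,O-dimethylhydroxylamine (Weinreb amide synthesis), to which the ketal and the C4 stereocentre (β to the ester) are inert.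

Step 9
Reactants: 10 [(1Z,9R)-10-bromo-9-methyldec-1-en-1-yl]benzene; 15 (3R)-N,4,4-trimethoxy-N,3-dimethylpentanamide
Product: 17 (3R,7R,14Z)-2,2-dimethoxy-3,7-dimethyl-15-phenylpentadec-14-en-5-one, via Grignard reagent 16 (not isolated)
Conditions: 10, Mg, THF, 40 °C; then 15, THF, 0 °C; pH 7 phosphate buffer
Reagents that add atoms: none
Why: Weinreb ketone synthesis, in which the chelated tetrahedral adduct prevents over-addition; this joins C6 to C1′, and neither stereocentre is α to the new carbonyl group.

Step 10
Reactants: 17 (3R,7R,14Z)-2,2-dimethoxy-3,7-dimethyl-15-phenylpentadec-14-en-5-one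
Product: 19 (3S,4R)-3-methoxy-3,4-dimethyl-6-[(2R,9Z)-2-methyl-10-phenyldec-9-en-1-yl]-1,2-dioxan-6-ol (target ring numbering; C6 anomers), via hydroperoxy ketal 18 (not isolated)
Conditions: H2O2 (anhydrous, in Et2O, 2 equiv), CSA (5 mol %), Et2O, 0 °C; NaHCO3
Reagents that add atoms: hydrogen peroxide, OO
Why: Acid-catalysed perhydrolysis of the dimethyl ketal should give the α-methoxy hydroperoxide 18, whose OOH group adds to the C6 ketone to close the six-membered O1–O2–C3–C4–C5–C6 ring (intramolecular hemiketalisation, reversible, so C3 settles with OMe axial and cis to the C4 methyl), and because C3 keeps OMe while C6 receives OH the two peroxide-bearing carbons are differentiated.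

Step 11
Reactants: 19 (3S,4R)-3-methoxy-3,4-dimethyl-6-[(2R,9Z)-2-methyl-10-phenyldec-9-en-1-yl]-1,2-dioxan-6-ol
Product: 20 (3S,4R)-3-methoxy-3,4-dimethyl-6-[(2R,9Z)-2-methyl-10-phenyldec-9-en-1-yl]-1,2-dioxan-6-yl acetate (C6 anomers)
Conditions: Ac2O, Et3N, DMAP (10 mol %), CH2Cl2, 0 °C
Reagents that add atoms: acetic anhydride, CC(=O)OC(C)=O
Why: DMAP-catalysed O-acylation of the cyclic hemiketal hydroxyl, the reaction type that converts lactols into anomeric acetates, should place the only good leaving group on C6 and leave the C3 methyl ketal untouched.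

Step 12
Reactants: 20 (3S,4R)-3-methoxy-3,4-dimethyl-6-[(2R,9Z)-2-methyl-10-phenyldec-9-en-1-yl]-1,2-dioxan-6-yl acetate
Product: 22 (3S,4R,6S)-3-methoxy-3,4,6-trimethyl-6-[(2R,9Z)-2-methyl-10-phenyldec-9-en-1-yl]-1,2-dioxane, via peroxycarbenium ion 21 (not isolated)
Conditions: AlMe3 (3 equiv), CH2Cl2, −78 → −40 °C; aq. Rochelle salt
Reagents that add atoms: trimethylaluminium, C[Al](C)C
Why: Proposed new method: AlMe3 binds the acetate carbonyl of 20 and the O1 lone pair expels the acetate, so both C6 anomers funnel into one 1,2-dioxan-3-ylium (peroxycarbenium) ion 21 paired with [Me3Al–OAc]−, which returns a methyl group to C6; no ring is closed, the ring made in step 10 is only substituted. The closest known reaction types are the Lewis-acid-mediated additions of allylsilanes and silyl enol ethers to 3-alkoxy-1,2-dioxanes and 1,2-dioxolanes through peroxycarbenium ions, which also build quaternary peroxide carbons, and the C-methylation of anomeric acetates and fluorides by trialkylaluminium reagents through oxocarbenium ions. The new stereocentre C6 is controlled by C4: in the half-chair of 21 (C5–C6=O1–O2 coplanar) the C4 methyl is pseudoequatorial and the C3 methoxy pseudoaxial, and methyl is delivered along the axial trajectory on the face syn to the axial C4–H and anti to C3–OMe, the only approach that leads directly to a chair and avoids a 1,3-diaxial CH3/CH3 contact. This puts the new methyl axial and trans to the C4 methyl and the side chain equatorial, i.e. (6S), the arrangement in the stable chair of the target. The step needs ionisation at C6 rather than C3, secured by the acetate (a far better Lewis base and nucleofuge than the C3 methyl ketal at −78 °C), and C–O ionisation rather than attack on the O–O bond, favoured by the low temperature and by both peroxide carbons being fully substituted. Either C3 epimer of 20 should give the same C6 configuration, and C3 is corrected in step 13.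

Step 13
Reactants: 22 (3S,4R,6S)-3-methoxy-3,4,6-trimethyl-6-[(2R,9Z)-2-methyl-10-phenyldec-9-en-1-yl]-1,2-dioxane
Product: 23 (3S,4R,6S)-3,4,6-trimethyl-6-[(2R,9Z)-2-methyl-10-phenyldec-9-en-1-yl]-1,2-dioxan-3-ol (target)
Conditions: p-TsOH·H2O (10 mol %), THF/H2O (4:1), 0 °C → rt
Reagents that add atoms: water, O
Why: Acid-catalysed hydrolysis of the mixed methyl peroxyketal through the C3 peroxycarbenium ion followed by ring–chain equilibration of the peroxyhemiketal, which places OH axial (anomeric effect) and CH3 equatorial, i.e. (3S), whichever C3 epimer of 22 enters; the fully substituted dialkyl peroxide at C6 and the Z-styrene are inert to dilute acid, and enolisation towards C4 is slow at this acidity.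

**Compound list**

1 | hept-6-yn-1-ol | OCCCCCC#C | starting material
2 | iodobenzene | Ic1ccccc1 | starting material
3 | 7-phenylhept-6-yn-1-ol | OCCCCCC#Cc1ccccc1 | intermediate
4 | (Z)-7-phenylhept-6-en-1-ol | OCCCCC/C=C\c1ccccc1 | intermediate
5 | (Z)-(7-bromohept-1-en-1-yl)benzene | BrCCCCC/C=C\c1ccccc1 | intermediate
6 | (S)-3-bromo-2-methylpropan-1-ol | C[C@H](CBr)CO | starting material
7 | [(6Z)-7-phenylhept-6-en-1-yl]magnesium bromide (not isolated) | Br[Mg]CCCCC/C=C\c1ccccc1 | intermediate
8 | chloromagnesium (2S)-3-bromo-2-methylpropan-1-olate (not isolated) | C[C@H](CBr)CO[Mg]Cl | intermediate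
9 | (2R,9Z)-2-methyl-10-phenyldec-9-en-1-ol | C[C@H](CCCCCC/C=C\c1ccccc1)CO | intermediate
10 | [(1Z,9R)-10-bromo-9-methyldec-1-en-1-yl]benzene | C[C@H](CCCCCC/C=C\c1ccccc1)CBr | intermediate
11 | (R)-4-methoxy-2-methyl-4-oxobutanoic acid | COC(=O)C[C@@H](C)C(=O)O | starting material
12 | methyl (3R)-4-chloro-3-methyl-4-oxobutanoate (not isolated) | COC(=O)C[C@@H](C)C(=O)Cl | intermediate
13 | methyl (3R)-3-methyl-4-oxopentanoate | COC(=O)C[C@@H](C)C(C)=O | intermediate
14 | methyl (3R)-4,4-dimethoxy-3-methylpentanoate | COC(=O)C[C@@H](C)C(C)(OC)OC | intermediate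
15 | (3R)-N,4,4-trimethoxy-N,3-dimethylpentanamide | CON(C)C(=O)C[C@@H](C)C(C)(OC)OC | intermediate
16 | [(2R,9Z)-2-methyl-10-phenyldec-9-en-1-yl]magnesium bromide (not isolated) | C[C@H](CCCCCC/C=C\c1ccccc1)C[Mg]Br | intermediate
17 | (3R,7R,14Z)-2,2-dimethoxy-3,7-dimethyl-15-phenylpentadec-14-en-5-one | C[C@H](CCCCCC/C=C\c1ccccc1)CC(=O)C[C@@H](C)C(C)(OC)OC | intermediate
18 | (3R,7R,14Z)-2-hydroperoxy-2-methoxy-3,7-dimethyl-15-phenylpentadec-14-en-5-one (C2 epimers, not isolated) | C[C@H](CCCCCC/C=C\c1ccccc1)CC(=O)C[C@@H](C)C(C)(OC)OO | intermediate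
19 | (3S,4R)-3-methoxy-3,4-dimethyl-6-[(2R,9Z)-2-methyl-10-phenyldec-9-en-1-yl]-1,2-dioxan-6-ol (C6 anomers; expected major C3 epimer shown) | C[C@H](CCCCCC/C=C\c1ccccc1)CC1(O)C[C@@H](C)[C@@](C)(OC)OO1 | intermediate
20 | (3S,4R)-3-methoxy-3,4-dimethyl-6-[(2R,9Z)-2-methyl-10-phenyldec-9-en-1-yl]-1,2-dioxan-6-yl acetate (C6 anomers) | C[C@H](CCCCCC/C=C\c1ccccc1)CC1(OC(C)=O)C[C@@H](C)[C@@](C)(OC)OO1 | intermediate
21 | (3S,4R)-3-methoxy-3,4-dimethyl-6-[(2R,9Z)-2-methyl-10-phenyldec-9-en-1-yl]-4,5-dihydro-3H-1,2-dioxin-1-ium (not isolated) | C[C@H](CCCCCC/C=C\c1ccccc1)CC1=[O+]O[C@](C)(OC)[C@H](C)C1 | intermediate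
22 | (3S,4R,6S)-3-methoxy-3,4,6-trimethyl-6-[(2R,9Z)-2-methyl-10-phenyldec-9-en-1-yl]-1,2-dioxane | C[C@H](CCCCCC/C=C\c1ccccc1)C[C@@]1(C)C[C@@H](C)[C@@](C)(OC)OO1 | intermediate
23 | (3S,4R,6S)-3,4,6-trimethyl-6-[(2R,9Z)-2-methyl-10-phenyldec-9-en-1-yl]-1,2-dioxan-3-ol | C[C@H](CCCCCC/C=C\c1ccccc1)C[C@@]1(C)C[C@@H](C)[C@@](C)(O)OO1 | target

**Summary**

Total step count: 13. Longest linear sequence: 10 steps (steps 1–5 and 9–13, from hept-6-yn-1-ol); steps 6–8 form the second branch.

**Steps most likely to fail**

Step 12 (Proposed new method). The organoaluminium may attack or reduce the O–O bond. The Lewis acid may trigger heterolytic O–O cleavage with carbon migration instead of C6–OAc ionisation. The cation may lose a proton to an enol peroxide, or C3 may ionise. The fallback uses known chemistry and closes the peroxide ring by C–O bond formation onto an alkene. It sets out from ketone 17. Wittig methylenation (Ph3P=CH2, THF, 0 °C) would give (3R,7R,14Z)-2,2-dimethoxy-3,7-dimethyl-5-methylidene-15-phenylpentadec-14-ene F1. Perhydrolysis of its ketal (ethereal H2O2, PPTS, 0 °C) would give (3R,7R,14Z)-2-hydroperoxy-2-methoxy-3,7-dimethyl-5-methylidene-15-phenylpentadec-14-ene F2. Cycloperoxymercuration (Hg(OAc)2, CH2Cl2, 0 °C; 6-exo attack of the OOH group at C6) would give {[(4R)-3-methoxy-3,4-dimethyl-6-[(2R,9Z)-2-methyl-10-phenyldec-9-en-1-yl]-1,2-dioxan-6-yl]methyl}mercury(II) acetate F3. Hydridodemercuration (NaBH4, aq. NaOH, 0 °C) would then give methyl peroxyketal 22, where the fallback comes back to the route. The facial selectivity of this closure is expected to be moderate only, so the C6 epimer would have to be removed by chromatography at 22.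

Step 11. Under basic acylation the hemiketal may open to the hydroperoxy ketone, so that the OOH group is acylated instead, or the hindered tertiary hydroxyl may not react. The fallback replaces acyl transfer by a non-basic deoxyfluorination and sets out from hemiketal 19. DAST (CH2Cl2, −78 °C) would give (3S,4R)-6-fluoro-3-methoxy-3,4-dimethyl-6-[(2R,9Z)-2-methyl-10-phenyldec-9-en-1-yl]-1,2-dioxane F4. This anomeric-type fluoride would then be treated with AlMe3 as in step 12 (trialkylaluminium substitution of anomeric fluorides) and come back to the route at 22.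

Step 4. Substitution at the β-branched bromide that carries a neighbouring alkoxide may be slow, so that homocoupling of the Grignard reagent or oxetane formation from the alkoxide wins. The fallback reverses the roles of the partners, so that the unbranched bromide becomes the electrophile, and sets out from bromo alcohol 6. Silylation (TBSCl, imidazole, CH2Cl2) would give (S)-(3-bromo-2-methylpropoxy)(tert-butyl)dimethylsilane F5. Magnesium in THF would convert it into [(2S)-3-{[tert-butyl(dimethyl)silyl]oxy}-2-methylpropyl]magnesium bromide F6. Coupling with bromide 5 (Li2CuCl4 cat., THF, 0 °C) would give tert-butyl(dimethyl){[(2R,9Z)-2-methyl-10-phenyldec-9-en-1-yl]oxy}silane F7, and TBAF (THF, rt) would give alcohol 9, where the fallback comes back to the route.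

**Further compounds**

F1 | step 12 | (3R,7R,14Z)-2,2-dimethoxy-3,7-dimethyl-5-methylidene-15-phenylpentadec-14-ene | C[C@H](CCCCCC/C=C\c1ccccc1)CC(=C)C[C@@H](C)C(C)(OC)OC
F2 | step 12 | (3R,7R,14Z)-2-hydroperoxy-2-methoxy-3,7-dimethyl-5-methylidene-15-phenylpentadec-14-ene (C2 epimers) | C[C@H](CCCCCC/C=C\c1ccccc1)CC(=C)C[C@@H](C)C(C)(OC)OO
F3 | step 12 | {[(4R)-3-methoxy-3,4-dimethyl-6-[(2R,9Z)-2-methyl-10-phenyldec-9-en-1-yl]-1,2-dioxan-6-yl]methyl}mercury(II) acetate (C3 and C6 epimers) | C[C@H](CCCCCC/C=C\c1ccccc1)CC1(C[Hg]OC(C)=O)C[C@@H](C)C(C)(OC)OO1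
F4 | step 11 | (3S,4R)-6-fluoro-3-methoxy-3,4-dimethyl-6-[(2R,9Z)-2-methyl-10-phenyldec-9-en-1-yl]-1,2-dioxane (C6 anomers) | C[C@H](CCCCCC/C=C\c1ccccc1)CC1(F)C[C@@H](C)[C@@](C)(OC)OO1
F5 | step 4 | (S)-(3-bromo-2-methylpropoxy)(tert-butyl)dimethylsilane | C[C@H](CBr)CO[Si](C)(C)C(C)(C)C
F6 | step 4 | [(2S)-3-{[tert-butyl(dimethyl)silyl]oxy}-2-methylpropyl]magnesium bromide | C[C@H](C[Mg]Br)CO[Si](C)(C)C(C)(C)C
F7 | step 4 | tert-butyl(dimethyl){[(2R,9Z)-2-methyl-10-phenyldec-9-en-1-yl]oxy}silane | C[C@H](CCCCCC/C=C\c1ccccc1)CO[Si](C)(C)C(C)(C)C
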